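Complex with two exchanged is paid for in incoming ligand: each starting complex lost has spent one ligand, and each complex with two exchanged has spent one more. Ligand unspent is therefore the charge minus both, counted per starting complex charged. Spring charges 0.950 ligand per starting complex, and the product needs two, which makes incoming ligand the limiting reagent.

the same everywhere: starting complex 0.10 M

|  | incoming ligand | leaving ligand | remark | time |
|---|---|---|---|---|
| amber | 0.095 M | 0.20 M | run made earlier |  |
| blue | 0.048 M | 0.20 M | run made earlier |  |
| grey | 0.071 M | 0.20 M | run made earlier |  |
| spring | 0.0950 M | 0.200 M | everything together in a closed stirred flask, run for 3.0 d | 3.0 d |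
| dawn | 0.0950 M (fed, over 2.40 d) | 0.200 M | a stirred flask in which incoming ligand is dosed at a steady rate over 2.40 d without added volume, worked up at 3.0 d | 3.0 d |
| noon | 0.0950 M | 0.200 M | one stirred flow tank at steady state, fed with the mixture as stated, mean residence time 3.0 d |  |
| summer | 0.0950 M | 0.200 M | one stirred flow tank at steady state, fed with the mixture as stated, mean residence time 15.0 d |  |

| run | time / h | complex with two exchanged / % | starting complex / % |
|---|---|---|---|
| amber | 4.00 | 0 | 79 |
| amber | 10.0 | 5 | 67 |
| amber | 20.0 | 8 | 48 |
| amber | 30.0 | 13 | 41 |
| amber | 40.0 | 14 | 37 |
| blue | 8.00 | 0 | 83 |
| blue | 15.0 | 2 | 76 |
| blue | 25.0 | 2 | 69 |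
| blue | 30.0 | 4 | 68 |
| blue | 40.0 | 7 | 62 |
| grey | 4.00 | 0 | 85 |
| grey | 10.0 | 3 | 73 |
| grey | 20.0 | 8 | 63 |
| grey | 30.0 | 10 | 52 |
| grey | 40.0 | 10 | 52 |

(each reading ± 1.5 percentage points)
1. the set-up with the highest amount of complex with two exchanged at the outlet or at the end, in percent of the starting complex put in ("none" if the first two lie within 2 percentage points) (spring / dawn / noon / summer / none)
2. amount of complex with two exchanged at the outlet or at the end, in percent of the starting complex put in, spring
3. amount of complex with two exchanged at the outlet or at the end, in percent of the starting complex put in, dawn
4. amount of complex with two exchanged at the outlet or at the end, in percent of the starting complex put in, noon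
5. amount of complex with two exchanged at the outlet or at the end, in percent of the starting complex put in, summer
- the stated concentrations are those of everything mixed, before any reaction; amounts are the same in each set-up
- the feed brings no volume worth counting
- the earlier runs were made in a closed, stirred flask

Spring is the amber recipe run on to 3.0 d, so the amber readings carry over. Leaving ligand is charged at 0.200 M in amber, blue, grey and spring, so its effect cannot be read from these runs.

In amber, the balance leaves 35.0% unspent at 20.0 h and 18.0% at 40.0 h. Of the ligand spent between those readings, 35.3% went into the second exchange; call this reading the late share. By this reckoning, a point misjudged in the ligand charge passes into the unspent ligand and moves the product by about 35.3% of a point. As for time, unspent ligand in amber fell to about half in 20.0 h, so at that pace 5.94% is reckoned to stand at 3.0 d, and that remainder is worth 2.1 percentage points of product. Each reading carries a scatter of 1.5 points. Joining the amber reading to the late share gives spring 18.3%.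

The forecast gives 20% for spring, 14.5% for dawn, 18% for noon and 26.5% for summer, and chooses summer, holding summer “above the batch limit because back-mixing favours a second exchange”. The reckoning above gives a lower spring figure and does not reach the other flasks.

The flasks give 19.3% for spring, 13.5% for dawn, 13.8% for noon and 12.8% for summer, so the best is spring.

    starting complex + incoming ligand → leaving ligand + complex with one exchanged (k = 0.560 M⁻¹ h⁻¹)
    complex with one exchanged + incoming ligand → leaving ligand + complex with two exchanged (k = 0.410 M⁻¹ h⁻¹)
    complex with one exchanged → side product (k = 0.0190 h⁻¹)

Spring is not at rest at 3.0 d: 7.57% of its own ligand charge remains, and 16.9% of the starting complex charged stands as complex with one exchanged. By 30.0 d, product reaches 20.7% from 19.3%, while side product goes from 32.4% to 53.7%. Of the ligand spent in that stretch of spring, 19.1% went into the second exchange, against the late share of 35.3% read in amber. Counted from the start, spring at 30.0 d has put 21.7% of its spent ligand into the second exchange, and the summer outlet, holding 29.6% starting complex, 15.4%.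

With 0.060 M of starting complex, the late share on the whole charge gives 55.9%. That neighbour of spring holds 33.1% at 3.00 d, with 26.1% of its ligand unspent.

The data stem from a simulated flask for substances that don't exist; noise was put on by code.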